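**Assumptions:** Tabularin has no stereocenters, so the "single enantiomer" is just the achiral compound and no stereochemical control is needed. Methyl 3,5-dihydroxy-4-methoxybenzoate is taken as commercially available.

## Retrosynthetic overview
1. Tabularin is 5,7-dihydroxy-6-methoxy-2-(2,4,5-trimethoxyphenyl)chromone, so the last step is removal of two benzyl ethers from the A-ring.
2. Key step: a one-pot Pd-catalysed three-component carbonylative Sonogashira/oxa-Michael annulation of an o-iodophenol, CO and an aryl alkyne. It forms the C4a–C4 bond and the C2–O1 bond and closes the pyranone ring, instead of using Baker–Venkataraman or chalcone oxidative cyclisation.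
3. The o-iodophenol is 2-iodo-3,5-bis(benzyloxy)-4-methoxyphenol. It comes from methyl 3,5-dihydroxy-4-methoxybenzoate by benzylation, ester to aldehyde, Baeyer–Villiger/Dakin conversion of CHO to OH, and ortho-iodination (the two ortho positions are equivalent, so there is no regiochemistry problem).
4. The alkyne is 2,4,5-trimethoxyphenylacetylene, made from 2,4,5-trimethoxybenzaldehyde by Ohira–Bestmann homologation.
5. Ring order: ring A is the starting arene, ring C (pyranone) is formed in step 7, and ring B is delivered intact by the alkyne.

## Route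

**Step 1**
Reactants: 1 (methyl 3,5-dihydroxy-4-methoxybenzoate); 2 (benzyl bromide)
Product: 3 (methyl 3,5-bis(benzyloxy)-4-methoxybenzoate)
Conditions: BnBr (2.3 equiv), K2CO3, DMF, 60 °C
Reagents that add atoms: BnBr, BrCc1ccccc1
Why: Williamson etherification caps both phenols as benzyl ethers, which are stable to Pd/CO and removable at the end by hydrogenolysis; no stereocenter is involved.

**Step 2**
Reactants: 3
Product: 4 (3,5-bis(benzyloxy)-4-methoxybenzaldehyde)
Conditions: DIBAL-H (1.05 equiv), CH2Cl2, –78 °C, then Rochelle salt work-up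
Reagents that add atoms: none (hydride only)
Why: Partial ester-to-aldehyde reduction is controlled by the stable tetrahedral aluminium hemiacetal at –78 °C; no stereocenter.

**Step 3**
Reactants: 4; 5 (mCPBA)
Product: 6 (3,5-bis(benzyloxy)-4-methoxyphenyl formate)
Conditions: mCPBA (1.5 equiv), NaHCO3, CH2Cl2, 0 °C to rt
Reagents that add atoms: mCPBA, O=C(OO)c1cccc(Cl)c1
Why: In the Baeyer–Venkataraman-type (Dakin-like) Baeyer–Villiger oxidation, the electron-rich aryl group migrates in preference to H, giving the aryl formate; no stereocenter.

**Step 4**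
Reactants: 6
Product: 7 (3,5-bis(benzyloxy)-4-methoxyphenol)
Conditions: K2CO3, MeOH, rt
Reagents that add atoms: none (the formyl group is transferred to MeOH)
Why: Mild methanolysis of the formate ester releases the phenol, and the benzyl ethers are unaffected.

**Step 5**
Reactants: 7; 8 (N-iodosuccinimide)
Product: 9 (2-iodo-3,5-bis(benzyloxy)-4-methoxyphenol)
Conditions: NIS (1.0 equiv), MeCN, –20 °C to 0 °C
Reagents that add atoms: NIS, O=C1CCC(=O)N1I
Why: Electrophilic aromatic iodination goes ortho to the strongly activating OH; the para position is blocked by OMe and the two ortho positions are equivalent, so a single regioisomer forms.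

**Step 6**
Reactants: 10 (2,4,5-trimethoxybenzaldehyde); 11 (dimethyl (1-diazo-2-oxopropyl)phosphonate)
Product: 12 (1-ethynyl-2,4,5-trimethoxybenzene)
Conditions: 11 (1.2 equiv), K2CO3, MeOH, rt
Reagents that add atoms: Ohira–Bestmann reagent, CC(=O)C(=[N+]=[N-])P(=O)(OC)OC
Why: The Ohira–Bestmann one-carbon homologation generates dimethyl diazomethylphosphonate in situ, which converts the aldehyde to the terminal alkyne via a vinylidene carbene and 1,2-aryl shift.

**Step 7 (key step)**
Reactants: 9; 12; 13 (carbon monoxide)
Product: 14 (5,7-bis(benzyloxy)-6-methoxy-2-(2,4,5-trimethoxyphenyl)-4H-chromen-4-one)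
Conditions: PdCl2(PPh3)2 (5 mol %), Et3N, CO (balloon, 1 atm), DMF, 80 °C, Cu-free
Reagents that add atoms: CO, [C-]#[O+]
Why: Carbonylative Sonogashira annulation: oxidative addition of Ar–I, CO insertion, alkyne coupling to give an o-hydroxyaryl ynone, and 6-endo phenoxide conjugate addition to form the flavone. Pd-only conditions and CO are used to favour the flavone over the 5-exo 2-arylbenzofuran, and the product is achiral.

**Step 8**
Reactants: 14
Product: 15 (Tabularin)
Conditions: H2 (1 atm), 10% Pd/C, THF/MeOH, rt, monitored to avoid over-reduction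
Reagents that add atoms: none (H2 only; toluene is the by-product)
Why: Catalytic hydrogenolysis cleaves the aryl benzyl ethers and leaves the methyl ethers and the conjugated C2=C3 bond intact; the 5-OH is stabilised by H-bonding to the C4 carbonyl.

## Compound list
1 | methyl 3,5-dihydroxy-4-methoxybenzoate | COC(=O)c1cc(O)c(OC)c(O)c1 | starting material
2 | benzyl bromide | BrCc1ccccc1 | reagent/starting material
3 | methyl 3,5-bis(benzyloxy)-4-methoxybenzoate | COC(=O)c1cc(OCc2ccccc2)c(OC)c(OCc2ccccc2)c1 | intermediate
4 | 3,5-bis(benzyloxy)-4-methoxybenzaldehyde | O=Cc1cc(OCc2ccccc2)c(OC)c(OCc2ccccc2)c1 | intermediate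
5 | mCPBA | O=C(OO)c1cccc(Cl)c1 | reagent
6 | 3,5-bis(benzyloxy)-4-methoxyphenyl formate | O=COc1cc(OCc2ccccc2)c(OC)c(OCc2ccccc2)c1 | intermediate
7 | 3,5-bis(benzyloxy)-4-methoxyphenol | Oc1cc(OCc2ccccc2)c(OC)c(OCc2ccccc2)c1 | intermediate
8 | N-iodosuccinimide | O=C1CCC(=O)N1I | reagent
9 | 2-iodo-3,5-bis(benzyloxy)-4-methoxyphenol | Oc1cc(OCc2ccccc2)c(OC)c(OCc2ccccc2)c1I | intermediate
10 | 2,4,5-trimethoxybenzaldehyde | COc1cc(OC)c(C=O)cc1OC | starting material
11 | dimethyl (1-diazo-2-oxopropyl)phosphonate | CC(=O)C(=[N+]=[N-])P(=O)(OC)OC | reagent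
12 | 1-ethynyl-2,4,5-trimethoxybenzene | COc1cc(OC)c(C#C)cc1OC | intermediate
13 | carbon monoxide | [C-]#[O+] | reagent
14 | 5,7-bis(benzyloxy)-6-methoxy-2-(2,4,5-trimethoxyphenyl)chromen-4-one | COc1cc(OC)c(-c2cc(=O)c3c(OCc4ccccc4)c(OC)c(OCc4ccccc4)cc3o2)cc1OC | intermediate
15 | Tabularin (5,7-dihydroxy-6-methoxy-2-(2,4,5-trimethoxyphenyl)chromen-4-one; achiral) | COc1cc(OC)c(-c2cc(=O)c3c(O)c(OC)c(O)cc3o2)cc1OC | target

## Totals
- Total steps: 8.
- Longest linear sequence: 7 (1 → 3 → 4 → 6 → 7 → 9 → 14 → 15); the alkyne preparation in step 6 is a parallel branch.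

## Three steps most likely to fail
1. **Step 7, carbonylative annulation.** The iodide is flanked by OH and OBn, which hinders oxidative addition, and 2-arylbenzofuran or uncyclised ynone may form instead.
   Fallback: change the ring-C construction. Make the 2-hydroxyacetophenone by BF3·OEt2/AcOH Fries acetylation of phenol 7, then use a Baker–Venkataraman aroylation with 2,4,5-trimethoxybenzoyl chloride and acid cyclodehydration.
2. **Step 5, mono-iodination.** The electron-rich phenol may give diiodide or quinone-type oxidation products.
   Fallback: install the ortho carbon differently. Convert phenol 7 to its O-diethylcarbamate, then directed ortho-lithiation and quench with I2, then cleave the carbamate.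
3. **Step 8, hydrogenolysis.** C2=C3 may be reduced to the flavanone, or the reaction may stall.
   Fallback: use bis-MOM protection in place of benzyl (MOMCl in step 1 and the corresponding intermediates), and remove it at the end with HCl/MeOH, so that no reduction is needed.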